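**Plan**

- Retrosynthesis: the silyl and acetyl groups are removed and the 6β,7α-diol is traced to a 6β-oxygenated 8-en-7-one; C9–C11 is cut (side-chain organolithium plus C9 ketone, then 1,3-oxidative transposition); then C3–C4 of ring A is cut; finally C10–C1 and C10–C20 lead back to (R)-carvone.
- Enabling feature: carvone is ring B as it stands (C5 stereocentre, C8 methyl, C7=C8–C9=O) and its isopropenyl carbon is C4, so an allyl group on C10 places C3 one bond away from a tertiary C4 cation.
- Forward: two enolate alkylations build quaternary C10; HCl/SnCl4 closes ring A; dechlorination; γ-oxidation to the 7-ene-6,9-dione and hydride at C6; the (Z)-C5 iodide, made from (Z)-3-methylpent-2-en-4-yn-1-ol, is joined at C9 as its organolithium; oxidative transposition, directed reduction, O7 silylation, O6 acetylation, desilylation.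
- Stereochemistry: C5 comes from (R)-carvone; C10 from allylation anti to the isopropenyl group; 6β-O from α-face hydride attack on the 6-ketone; 7α-OH from hydride delivered by the 6β-hydroxyl; 13Z is bought with the enynol and never disturbed.

Key step: step 3

Remark: positions are given in labdane numbering (decalin C1–C10, side chain C11–C16, C17 on C8, C20 on C10), β means the face of the C10 methyl, and (Z)-3-methylpent-2-en-4-yn-1-ol is assumed to be purchasable as the pure Z isomer.

**Route**

Step 1
Reactants: 1 (R)-carvone; 2 iodomethane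
Product: 4 (5R)-2,6-dimethyl-5-(prop-1-en-2-yl)cyclohex-2-en-1-one (6-methylcarvone; C6 epimers), via lithium enolate 3 (not isolated)
Conditions: LiN(i-Pr)2, THF, −78 °C; then MeI, −78 to 0 °C
Reagents that add atoms: iodomethane (2), CI
Why: Kinetic α′-deprotonation gives the cross-conjugated enolate, and its C-methylation (enolate alkylation) puts the future C20 methyl on the future C10; the epimer mixture at this carbon does not matter because step 2 makes it planar again.

Step 2
Reactants: 4 6-methylcarvone; 5 allyl bromide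
Product: 7 (5S,6S)-2,6-dimethyl-6-(prop-2-en-1-yl)-5-(prop-1-en-2-yl)cyclohex-2-en-1-one (allyl trans to isopropenyl), via lithium enolate 6 (not isolated)
Conditions: LiN(i-Pr)2, THF, −78 to 0 °C; then allyl bromide, HMPA, −78 °C to rt
Reagents that add atoms: allyl bromide (5), C=CCBr
Why: Enolate alkylation: allyl bromide should attack the tetrasubstituted enolate on the face opposite the adjacent isopropenyl group, which sets quaternary C10 with allyl trans and methyl cis to isopropenyl.

Step 3
Reactants: 7 (5S,6S)-6-allyl-6-methylcarvone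
Product: 9 (4aS,8aS)-7-chloro-2,5,5,8a-tetramethyl-4a,5,6,7,8,8a-hexahydronaphthalen-1(4H)-one (trans-decalin; C2 chloride epimers in labdane numbering), via tertiary chloride 8 (not isolated)
Conditions: HCl (g), CH2Cl2, −20 °C; then SnCl4, −78 to −20 °C
Reagents that add atoms: hydrogen chloride, Cl
Why: Markovnikov addition of HCl to the 1,1-disubstituted isopropenyl group gives tertiary chloride 8, which SnCl4 ionises to the C4 tertiary cation; the terminal allyl carbon C3 attacks it to form C3–C4, and the secondary C2 cation is trapped by chloride from SnCl5−. This is a cation–olefin (Prins-type) cyclisation with halide termination, a known reaction type for tertiary cations and monosubstituted alkenes. Ring A closes in the 6-endo-trig mode with respect to the allyl double bond, the Markovnikov sense that avoids the primary cation of a 5-exo closure, through a chair transition state with both tethers equatorial on ring B. The ring fusion is not created here, since C5 and C10 are fixed and the trans relationship of allyl and isopropenyl can only give the trans-decalin; the only new stereocentre is the C2 chloride, formed as both epimers and deleted in step 4. The step needs ionisation at the isopropenyl-derived carbon and not at the allyl group, and capture by C3 faster than proton loss or 1,2-hydride shift from C5; the first is secured by tertiary versus secondary cation stability and by SnCl4 complexation of the enone, the second by low temperature and a chloride-rich medium in which unproductive ionisation returns to 8.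

Step 4
Reactants: 9 chloro-decalin enone
Product: 10 (4aS,8aS)-2,5,5,8a-tetramethyl-4a,5,6,7,8,8a-hexahydronaphthalen-1(4H)-one
Conditions: Bu3SnH, AIBN (cat.), toluene, 100 °C
Reagents that add atoms: none
Why: Radical-chain hydrodehalogenation: the stannyl radical abstracts the secondary chlorine and the C2 radical, remote from the enone, is quenched by Bu3SnH, so both C2 epimers converge on one compound.

Step 5
Reactants: 10 bicyclic 7-en-9-one
Product: 11 (4aS,8aS)-2,5,5,8a-tetramethyl-4a,5,6,7,8,8a-hexahydronaphthalene-1,4-dione (7-ene-6,9-dione in labdane numbering)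
Conditions: Pd(OH)2 on carbon (cat.), t-BuOOH, K2CO3, CH2Cl2, 4 °C
Reagents that add atoms: tert-butyl hydroperoxide, CC(C)(C)OO
Why: Palladium-mediated tert-butylperoxyl radical oxidation of an enone at its γ-methylene (allylic C–H oxidation, the isophorone-to-ketoisophorone pattern) should attack C6, the only secondary allylic C–H; no stereocentre is formed and the trans ring fusion at C5 is the more stable arrangement.

Step 6
Reactants: 11 ene-dione
Product: 12 (4R,4aS,8aS)-4-hydroxy-2,5,5,8a-tetramethyl-4a,5,6,7,8,8a-hexahydronaphthalen-1(4H)-one (6β-hydroxy-7-en-9-one)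
Conditions: NaBH4, CeCl3·7H2O, MeOH, −78 °C
Reagents that add atoms: none
Why: Luche reduction: CeCl3 enforces 1,2-addition, the C9 carbonyl is shielded by quaternary C10 and the C8 methyl so hydride should go to C6 (as ketoisophorone is reduced at its less hindered carbonyl), and it arrives from the α face because the β face is closed by the axial C10 and C4 methyls, giving the 6β-alcohol.

Step 7
Reactants: 12 6β-hydroxy enone
Product: 13 (4R,4aS,8aS)-2,5,5,8a-tetramethyl-4-[(triethylsilyl)oxy]-4a,5,6,7,8,8a-hexahydronaphthalen-1(4H)-one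
Conditions: Et3SiOTf, 2,6-lutidine, CH2Cl2, −78 to 0 °C
Reagents that add atoms: triethylsilyl trifluoromethanesulfonate, CC[Si](CC)(CC)OS(=O)(=O)C(F)(F)F
Why: Silyl triflate silylation is strong enough for the hindered axial alcohol and gives an ether that tolerates the organolithium and the chromium oxidant of steps 12 and 13.

Step 8
Reactants: 14 (Z)-3-methylpent-2-en-4-yn-1-ol
Product: 15 tert-butyl{[(2Z)-3-methylpent-2-en-4-yn-1-yl]oxy}diphenylsilane
Conditions: t-BuPh2SiCl, imidazole, CH2Cl2, 0 °C to rt
Reagents that add atoms: tert-butyl(chloro)diphenylsilane, CC(C)(C)[Si](Cl)(c1ccccc1)c1ccccc1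
Why: Imidazole-promoted silylation of the primary allylic alcohol gives an ether stable to hydroboration, t-BuLi, chromium oxidant and mild acid.

Step 9
Reactants: 15 silylated enynol
Product: 16 tert-butyl{[(2Z)-3-methylpenta-2,4-dien-1-yl]oxy}diphenylsilane
Conditions: H2 (1 atm), Pd/CaCO3 poisoned with Pb(OAc)2, quinoline, hexane, rt
Reagents that add atoms: none
Why: Semihydrogenation on lead-poisoned palladium should stop at the vinyl group because the alkyne binds far more strongly than the diene, and the trisubstituted Z double bond is not touched.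

Step 10
Reactants: 16 (Z)-diene
Product: 18 (3Z)-5-[(tert-butyldiphenylsilyl)oxy]-3-methylpent-3-en-1-ol, via B-alkyl-9-BBN 17 (not isolated)
Conditions: 9-BBN, THF, 0 °C to rt; then NaOH, H2O2, 0 °C
Reagents that add atoms: hydrogen peroxide, OO
Why: Hydroboration–oxidation: the bulky borane adds only to the monosubstituted vinyl terminus with boron on the terminal carbon, the trisubstituted alkene being inert, and oxidation gives the primary homoallylic alcohol with the Z geometry intact.

Step 11
Reactants: 18 homoallylic alcohol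
Product: 19 tert-butyl{[(2Z)-5-iodo-3-methylpent-2-en-1-yl]oxy}diphenylsilane
Conditions: I2, PPh3, imidazole, CH2Cl2, 0 °C
Reagents that add atoms: iodine, II
Why: Appel-type iodination converts the primary alcohol into the iodide by SN2 displacement of the oxyphosphonium group without touching the allylic silyl ether or the alkene.

Step 12
Reactants: 19 (Z)-iodide; 13 6β-silyloxy enone
Product: 21 9-hydroxy-7,13-diene of the labdane skeleton carrying 6β-OSiEt3 and 15-OSiPh2t-Bu (13Z; at C9 hydroxyl β and side chain α expected), via organolithium 20 (not isolated)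
Conditions: 19, t-BuLi (2 equiv), Et2O, −78 °C; then 13, −78 to −20 °C; H2O
Reagents that add atoms: none
Why: Iodine–lithium exchange gives the primary homoallylic organolithium, which should add 1,2 to the non-enolisable C9 ketone from the α face opposite the C10 methyl; the C9 configuration is erased in step 13, so either epimer serves.

Step 13
Reactants: 21 tertiary allylic alcohol
Product: 22 (13Z)-15-[(tert-butyldiphenylsilyl)oxy]-6β-[(triethylsilyl)oxy]labda-8,13-dien-7-one
Conditions: [C5H5NH][CrO3Cl] (pyridinium chlorochromate), NaOAc, 4 Å molecular sieves, CH2Cl2, rt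
Reagents that add atoms: pyridinium chlorochromate, [O-][Cr](=O)(=O)Cl.c1cc[nH+]cc1
Why: Babler–Dauben oxidative transposition: the tertiary allylic chromate ester shifts [3,3] to C7 and is oxidised there, giving the tetrasubstituted 8-en-7-one; no stereocentre is formed, and the equatorial C6–H is poorly aligned with the carbonyl, so C6 should not epimerise under buffered conditions.

Step 14
Reactants: 22 6β-silyloxy enone
Product: 23 (13Z)-15-[(tert-butyldiphenylsilyl)oxy]-6β-hydroxylabda-8,13-dien-7-one
Conditions: PPTS, MeOH, rt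
Reagents that add atoms: none
Why: Acid-catalysed methanolysis removes the triethylsilyl ether far faster than the tert-butyldiphenylsilyl ether, and the weakly acidic medium should not enolise the ketol.

Step 15
Reactants: 23 6β-hydroxy enone
Product: 24 (13Z)-15-[(tert-butyldiphenylsilyl)oxy]labda-8,13-diene-6β,7α-diol
Conditions: Me4NBH(OAc)3, MeCN/AcOH (1:1), −30 to 0 °C
Reagents that add atoms: none
Why: Saksena–Evans hydroxyl-directed reduction: boron binds the axial 6β-oxygen and delivers hydride intramolecularly to the β face of C7, giving the trans-diaxial 6β,7α-diol; the reagent does not reduce the enone intermolecularly, which suppresses α-face attack.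

Step 16
Reactants: 24 6β,7α-diol
Product: 25 (13Z)-15-[(tert-butyldiphenylsilyl)oxy]-7α-[(triethylsilyl)oxy]labda-8,13-dien-6β-ol
Conditions: Et3SiCl, imidazole, DMF, 0 °C
Reagents that add atoms: chlorotriethylsilane, CC[Si](Cl)(CC)CC
Why: Site-selective silylation: the allylic 7α-hydroxyl reacts, whereas the 6β-hydroxyl, flanked by two syn-axial methyls, should not react at 0 °C.

Step 17
Reactants: 25 7-O-silyl diol
Product: 26 (13Z)-6β-acetoxy-15-[(tert-butyldiphenylsilyl)oxy]-7α-[(triethylsilyl)oxy]labda-8,13-diene
Conditions: Ac2O, DMAP, Et3N, CH2Cl2, 40 °C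
Reagents that add atoms: acetic anhydride, CC(=O)OC(C)=O
Why: DMAP-catalysed acylation of the one remaining free, hindered axial alcohol; with O7 blocked the acetate can only go to O6, and the trans-diaxial geometry prevents later acyl or silyl migration.

Step 18
Reactants: 26 acetate bis-silyl ether
Product: 27 (13Z)-6β-acetoxylabda-8,13-diene-7α,15-diol, (5S,6S,7S,10S), CNP0183298.2
Conditions: HF·pyridine, pyridine, THF, 0 °C to rt
Reagents that add atoms: none
Why: Fluoride cleavage of both silyl ethers under buffered, non-basic conditions leaves the acetate, the two allylic alcohols and both alkenes untouched.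

**Compound list**

1 | (R)-carvone, (5R)-2-methyl-5-(prop-1-en-2-yl)cyclohex-2-en-1-one | CC1=CC[C@H](CC1=O)C(C)=C | starting material
2 | iodomethane | CI | starting material
3 | lithium enolate of 1 (cross-conjugated) | CC1=CC[C@H](C=C1O[Li])C(C)=C | intermediate (not isolated)
4 | (5R)-2,6-dimethyl-5-(prop-1-en-2-yl)cyclohex-2-en-1-one, C6 epimer mixture | CC1=CC[C@@H](C(C)=C)C(C)C1=O | intermediate
5 | allyl bromide | C=CCBr | starting material
6 | lithium enolate of 4 (tetrasubstituted) | CC1=CC[C@@H](C(C)=C)C(C)=C1O[Li] | intermediate (not isolated)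
7 | (5S,6S)-2,6-dimethyl-6-(prop-2-en-1-yl)-5-(prop-1-en-2-yl)cyclohex-2-en-1-one | CC1=CC[C@@H](C(C)=C)[C@](C)(CC=C)C1=O | intermediate
8 | (5R,6S)-5-(2-chloropropan-2-yl)-2,6-dimethyl-6-(prop-2-en-1-yl)cyclohex-2-en-1-one | CC1=CC[C@@H](C(C)(C)Cl)[C@](C)(CC=C)C1=O | intermediate (not isolated)
9 | (4aS,8aS)-7-chloro-2,5,5,8a-tetramethyl-4a,5,6,7,8,8a-hexahydronaphthalen-1(4H)-one, chloride epimers | CC1=CC[C@H]2C(C)(C)CC(Cl)C[C@]2(C)C1=O | intermediate
10 | (4aS,8aS)-2,5,5,8a-tetramethyl-4a,5,6,7,8,8a-hexahydronaphthalen-1(4H)-one | CC1=CC[C@H]2C(C)(C)CCC[C@]2(C)C1=O | intermediate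
11 | (4aS,8aS)-2,5,5,8a-tetramethyl-4a,5,6,7,8,8a-hexahydronaphthalene-1,4-dione | CC1=CC(=O)[C@H]2C(C)(C)CCC[C@]2(C)C1=O | intermediate
12 | (4R,4aS,8aS)-4-hydroxy-2,5,5,8a-tetramethyl-4a,5,6,7,8,8a-hexahydronaphthalen-1(4H)-one | CC1=C[C@@H](O)[C@H]2C(C)(C)CCC[C@]2(C)C1=O | intermediate
13 | (4R,4aS,8aS)-2,5,5,8a-tetramethyl-4-[(triethylsilyl)oxy]-4a,5,6,7,8,8a-hexahydronaphthalen-1(4H)-one | CC1=C[C@@H](O[Si](CC)(CC)CC)[C@H]2C(C)(C)CCC[C@]2(C)C1=O | intermediate
14 | (Z)-3-methylpent-2-en-4-yn-1-ol | C#C/C(C)=C\CO | starting material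
15 | tert-butyl{[(2Z)-3-methylpent-2-en-4-yn-1-yl]oxy}diphenylsilane | C#C/C(C)=C\CO[Si](c1ccccc1)(c1ccccc1)C(C)(C)C | intermediate
16 | tert-butyl{[(2Z)-3-methylpenta-2,4-dien-1-yl]oxy}diphenylsilane | C=C/C(C)=C\CO[Si](c1ccccc1)(c1ccccc1)C(C)(C)C | intermediate
17 | 9-[(3Z)-5-(tert-butyldiphenylsilyloxy)-3-methylpent-3-en-1-yl]-9-borabicyclo[3.3.1]nonane | B1(CC/C(C)=C\CO[Si](c2ccccc2)(c2ccccc2)C(C)(C)C)C2CCCC1CCC2 | intermediate (not isolated)
18 | (3Z)-5-[(tert-butyldiphenylsilyl)oxy]-3-methylpent-3-en-1-ol | OCC/C(C)=C\CO[Si](c1ccccc1)(c1ccccc1)C(C)(C)C | intermediate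
19 | tert-butyl{[(2Z)-5-iodo-3-methylpent-2-en-1-yl]oxy}diphenylsilane | ICC/C(C)=C\CO[Si](c1ccccc1)(c1ccccc1)C(C)(C)C | intermediate
20 | [(3Z)-5-(tert-butyldiphenylsilyloxy)-3-methylpent-3-en-1-yl]lithium | [Li]CC/C(C)=C\CO[Si](c1ccccc1)(c1ccccc1)C(C)(C)C | intermediate (not isolated)
21 | 9-hydroxy-7,13-diene adduct (13Z; 6β-OSiEt3, 15-OSiPh2t-Bu; expected 9β-OH, side chain α) | CC1=C[C@@H](O[Si](CC)(CC)CC)[C@H]2C(C)(C)CCC[C@]2(C)[C@]1(O)CC/C(C)=C\CO[Si](c1ccccc1)(c1ccccc1)C(C)(C)C | intermediate
22 | (13Z)-15-[(tert-butyldiphenylsilyl)oxy]-6β-[(triethylsilyl)oxy]labda-8,13-dien-7-one | CC[Si](CC)(CC)O[C@@H]1C(=O)C(C)=C(CC/C(C)=C\CO[Si](c3ccccc3)(c3ccccc3)C(C)(C)C)[C@@]2(C)CCCC(C)(C)[C@H]12 | intermediate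
23 | (13Z)-15-[(tert-butyldiphenylsilyl)oxy]-6β-hydroxylabda-8,13-dien-7-one | O[C@@H]1C(=O)C(C)=C(CC/C(C)=C\CO[Si](c3ccccc3)(c3ccccc3)C(C)(C)C)[C@@]2(C)CCCC(C)(C)[C@H]12 | intermediate
24 | (13Z)-15-[(tert-butyldiphenylsilyl)oxy]labda-8,13-diene-6β,7α-diol | O[C@@H]1[C@@H](O)C(C)=C(CC/C(C)=C\CO[Si](c3ccccc3)(c3ccccc3)C(C)(C)C)[C@@]2(C)CCCC(C)(C)[C@H]12 | intermediate
25 | (13Z)-15-[(tert-butyldiphenylsilyl)oxy]-7α-[(triethylsilyl)oxy]labda-8,13-dien-6β-ol | O[C@@H]1[C@@H](O[Si](CC)(CC)CC)C(C)=C(CC/C(C)=C\CO[Si](c3ccccc3)(c3ccccc3)C(C)(C)C)[C@@]2(C)CCCC(C)(C)[C@H]12 | intermediate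
26 | (13Z)-6β-acetoxy-15-[(tert-butyldiphenylsilyl)oxy]-7α-[(triethylsilyl)oxy]labda-8,13-diene | CC(=O)O[C@@H]1[C@@H](O[Si](CC)(CC)CC)C(C)=C(CC/C(C)=C\CO[Si](c3ccccc3)(c3ccccc3)C(C)(C)C)[C@@]2(C)CCCC(C)(C)[C@H]12 | intermediate
27 | (13Z)-6β-acetoxylabda-8,13-diene-7α,15-diol, (5S,6S,7S,10S) | CC(=O)O[C@@H]1[C@@H](O)C(C)=C(CC/C(C)=C\CO)[C@@]2(C)CCCC(C)(C)[C@H]12 | target

**Step count and risks**

Total: 18 steps. Longest linear sequence: 14 steps from (R)-carvone (steps 1–7 and 12–18). The side-chain branch is 4 steps (8–11).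

Step 5 (γ-oxidation). Hydrogen abstraction may lack site selectivity (competition from the C8 methyl), stall on the hindered enone, or be accompanied by base-induced loss of the trans ring fusion. The fallback replaces radical C–H oxidation by enolate chemistry and sets out from 10. γ-Deprotonation with LiN(i-Pr)2 and trapping with Me3SiCl should give the 9-trimethylsilyloxy-6,8-diene F1. Dimethyldioxirane should oxidise its terminal C6=C7 bond (vinylogous Rubottom oxidation) to the 6α-hydroxy enone F2. MnO2 oxidation of this allylic alcohol rejoins the route at 11.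

Step 13 (oxidative transposition). The [3,3] shift of the chromate ester may be slowed by the neighbouring axial 6β-silyloxy group, leaving ionisation and dehydration to dienes as the main path. The fallback separates transposition from oxidation and sets out from 21. Catalytic O3ReOSiPh3 in Et2O should effect a redox-neutral 1,3-hydroxyl shift to the secondary 7-hydroxy-8-ene F3 (either C7 epimer). MnO2 then oxidises it to 22, where the route is rejoined.

Step 17 (acetylation of the 6β-hydroxyl). Acylation of the alcohol between two syn-axial methyls and next to the 7α-silyl ether may not proceed, or forcing conditions may strip the silyl ether. The fallback gives up protection of O7 and sets out from 24. Peracetylation under Lewis-acid catalysis (Ac2O, Sc(OTf)3, MeCN, −20 °C) should give the 6β,7α-diacetate F4. K2CO3 in MeOH should then remove the exposed allylic 7-acetate selectively, because the shielded 6β-acetate solvolyses far more slowly and cannot migrate across a trans-diaxial diol, giving the 6β-acetoxy-7α-ol F5. HF·pyridine removes the remaining silyl group and the route is rejoined at 27.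

Further compounds
F1 | step 5 | trimethyl{[(4aS,8aS)-2,5,5,8a-tetramethyl-4a,5,6,7,8,8a-hexahydronaphthalen-1-yl]oxy}silane (silyl dienol ether of 10) | C[Si](C)(C)OC1=C(C)C=C[C@H]2C(C)(C)CCC[C@]12C
F2 | step 5 | (4S,4aS,8aS)-4-hydroxy-2,5,5,8a-tetramethyl-4a,5,6,7,8,8a-hexahydronaphthalen-1(4H)-one (6α-hydroxy epimer of 12) | CC1=C[C@H](O)[C@H]2C(C)(C)CCC[C@]2(C)C1=O
F3 | step 13 | (13Z)-15-[(tert-butyldiphenylsilyl)oxy]-6β-[(triethylsilyl)oxy]labda-8,13-dien-7-ol (C7 epimers) | CC[Si](CC)(CC)O[C@@H]1C(O)C(C)=C(CC/C(C)=C\CO[Si](c3ccccc3)(c3ccccc3)C(C)(C)C)[C@@]2(C)CCCC(C)(C)[C@H]12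
F4 | step 17 | (13Z)-6β,7α-diacetoxy-15-[(tert-butyldiphenylsilyl)oxy]labda-8,13-diene | CC(=O)O[C@@H]1[C@@H](OC(C)=O)C(C)=C(CC/C(C)=C\CO[Si](c3ccccc3)(c3ccccc3)C(C)(C)C)[C@@]2(C)CCCC(C)(C)[C@H]12
F5 | step 17 | (13Z)-6β-acetoxy-15-[(tert-butyldiphenylsilyl)oxy]labda-8,13-dien-7α-ol | CC(=O)O[C@@H]1[C@@H](O)C(C)=C(CC/C(C)=C\CO[Si](c3ccccc3)(c3ccccc3)C(C)(C)C)[C@@]2(C)CCCC(C)(C)[C@H]12
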